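(Readings and results come from a simulation with constants of no real substance, noise included.)

Slowness was the first thing I read. At 6.00 min, Saturday's run held 4.0% of complex with one exchanged and Sunday's held 3.8%, with a third of the incoming ligand in.

the same everywhere: incoming ligand 15.8 mM (in portions, 3)
- Saturday's: starting complex 21 mM; run made earlier; portions every 6.0 min
- Sunday's: starting complex 33 mM; run made earlier; portions every 6.0 min
- flask: starting complex 15 mM; the portions of incoming ligand follow each other after 6.0 min, the first at the start; time 30 min

| run | time / min | complex with one exchanged / % | complex with three exchanged / % | starting complex / % | complex with two exchanged / % |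
|---|---|---|---|---|---|
| Saturday's | 2.00 | 0.9 | 0.2 | 97.9 | 0 |
| Saturday's | 3.00 | 2.7 | 0.1 | 96.6 | 0.2 |
| Saturday's | 4.00 | 3.1 | 0.2 | 96.0 | 0.4 |
| Saturday's | 6.00 | 4.0 | 0 | 93.4 | 0.2 |
| Saturday's | 10.0 | 8.6 | 0 | 87.6 | 0 |
| Saturday's | 15.0 | 15.4 | 0.3 | 78.3 | 0.5 |
| Saturday's | 25.0 | 24.9 | 0.4 | 65.3 | 0.7 |
| Sunday's | 1.33 | 0.6 | 0.1 | 98.6 | 0 |
| Sunday's | 4.00 | 2.4 | 0 | 95.6 | 0.1 |
| Sunday's | 6.00 | 3.8 | 0 | 94.1 | 0 |
| Sunday's | 10.0 | 8.2 | 0 | 86.7 | 0.3 |
| Sunday's | 15.0 | 13.1 | 0 | 78.2 | 0.5 |
| Sunday's | 20.0 | 19.0 | 0.4 | 71.4 | 0.3 |
| Sunday's | 25.0 | 21.8 | 0 | 66.3 | 0.8 |

(each reading ± 0.3 percentage points)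

- a reading or a percentage of starting complex is of its free form alone

* the species that holds most of what was charged as starting complex, at 30 min (complex with two exchanged / starting complex / complex with three exchanged / complex with one exchanged)
* the largest share itself, whichever of these holds it, in percent of the starting complex charged

Scaled to the whole charge, those readings gave me a full-charge rate of 0.0195 min⁻¹, a reading of the fraction of complex exchanged per minute if the whole charge stood there unused.

I reckoned with two slowings in this flask. First, the portions: over the run they counted as the whole charge present for 24.0 min of 30 min, a factor of 0.800. The exposure, full-charge rate times that time, was 0.468.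

Second, use. Starting complex was charged in the smaller amount, the limiting reagent, at 0.949 of the ligand charge. I took one ligand per exchange and let the rate run as the square of the fraction left. My reckoning for near-equal charges was exposure over one plus exposure, which gave 31.9% exchanged. On that reckoning the rate ended at a factor of 0.464 of its full-charge value.

Saturday's readings also fell short of the charge by 8.70% at 25.0 min. Taking that gap over unchanged, though it was read in another flask at another time, I expected 59.4% free starting complex.

The forecast said starting complex at 60%, within 56% to 64%, and noted: “Further exchange is slow”.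

The flask gave starting complex at 60.1%.

    starting complex + incoming ligand ⇌ leaving ligand + complex with one exchanged (K = 0.460, k = 0.0240 M⁻¹ s⁻¹)
    complex with one exchanged + incoming ligand ⇌ leaving ligand + complex with two exchanged (K = 1.10, k = 0.00320 M⁻¹ s⁻¹)
    complex with two exchanged + incoming ligand ⇌ leaving ligand + complex with three exchanged (K = 0.630, k = 0.0150 M⁻¹ s⁻¹)
    leaving ligand + starting complex ⇌ idle adduct, settled at all times (K = 45.0 M⁻¹)
    crystals ⇌ leaving ligand, rate k5*(cs5 - [leaving ligand]) while solid is left; crystals form when [leaving ligand] > cs5 (solubility = 5.80 mM, k = 0.0140 s⁻¹)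
    complex with three exchanged → over-reaction product (k = 2.20 × 10⁻⁶ s⁻¹)

Against my 31.9%, the flask held 30.7% exchanged at 30.0 min. At 14.6 min, the forward first exchange used ligand 39 times faster than the forward second. At the end, the flask held 29.7% of complex with one exchanged against 0.923% with two. The neighbour flask with 60 mM of starting complex had the same exposure at 0.263 equiv, and the balance for unequal charges gave 20.7% exchanged; it held 18.8%.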